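**Retrosynthetic overview**
1. Sodwanone B ⇐ acid isomerisation of a 5′,6′-epoxy-7′-ketone to the diosphenol ⇐ oxidation of the C3 carbinol ⇐ C13–C9′ bond by Stork–Danheiser addition of a left-half alkyllithium to a right-half vinylogous ester.
2. Right half (decalin bought): (S)-Wieland–Miescher ketone → gem-dimethylation/Δ5′ → C7′ allylic oxidation → C8′ methylation → enol ether → Δ5′ epoxide.
3. Left half: (S)-carvone supplies the cyclohexane and C7; double α′-alkylation builds quaternary C6; Criegee rearrangement turns isopropenyl into C7–O with retention.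
4. Key step: Ireland–Claisen [3,3] rearrangement of the C9 allylic acetate (from Wharton transposition, then Mitsunobu inversion) forms C11–C12 and sets C11; hydrogenation then sets C10.
5. Ring order: carbocycle (carvone) → oxepane by 7-endo epoxide opening after the Claisen → decalin (bought) → ring-B dienone/diosphenol unveiled last.

Assumptions: (S)-carvone, (S)-Wieland–Miescher ketone and 5-iodo-2-methylpent-2-ene are purchased; the oxepane C3 carbinol (and the side-chain epoxide before it) is carried as an epimer mixture that converges at step 19.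

Locants used below: left half C2–C11 (ring O between C2 and C7), linker C12–C13, right half C1′–C10′ (drimane numbering).

---

**Step 1**
Reactants: 1, (S)-(+)-carvone
Product: 2, trans-6-methylcarvone, (5S,6R)-2,6-dimethyl-5-(prop-1-en-2-yl)cyclohex-2-en-1-one
Conditions: LDA, THF, −78 °C; MeI, −78 → 0 °C
Reagents that add atoms: iodomethane, CI
Why: Kinetic α′-enolate alkylation of carvone; the new centre is re-enolised in step 2, so its configuration is irrelevant.

**Step 2**
Reactants: 2; 3, 5-iodo-2-methylpent-2-ene
Product: 4, (5R,6R)-2,6-dimethyl-6-(4-methylpent-3-en-1-yl)-5-(prop-1-en-2-yl)cyclohex-2-en-1-one (6-Me cis, homoprenyl trans to isopropenyl)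
Conditions: LDA, THF, −78 °C; 3, DMPU, −78 → 0 °C
Reagents that add atoms: none (3 is a reactant)
Why: Enolate alkylation anti to the adjacent isopropenyl group sets the C6 quaternary centre by substrate control (established for 6-methylcarvone).

**Step 3**
Reactants: 4
Product: 5, side-chain epoxide of 4 (2-(3,3-dimethyloxiran-2-yl)ethyl chain; epoxide epimers)
Conditions: mCPBA (1.0 equiv), NaHCO3, CH2Cl2, −10 °C
Reagents that add atoms: mCPBA, OOC(=O)c1cccc(Cl)c1
Why: Prilezhaev epoxidation is selective for the trisubstituted alkene over the 1,1-disubstituted isopropenyl and the enone; the new carbinol carbon later becomes C=O.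

**Step 4**
Reactants: 5
Product: 6, (1S,2R)-2-[2-(3,3-dimethyloxiran-2-yl)ethyl]-2,4-dimethyl-3-oxocyclohex-4-en-1-yl acetate (OAc cis to the quaternary methyl)
Conditions: O3, CH2Cl2/MeOH, −78 °C; then Ac2O, Et3N, DMAP, rt
Reagents that add atoms: ozone, [O-][O+]=O (ether oxygen); methanol, CO (acetate carbonyl oxygen via the methoxy hydroperoxide)
Why: Ozonolysis to the methoxy hydroperoxide and Criegee rearrangement (C→O shift with retention) convert isopropenyl into the C7 acetate with the bought configuration; enone and epoxide survive.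

**Step 5**
Reactants: 6
Product: 7, α,β-epoxy ketone of 6 (ring epoxide trans to OAc)
Conditions: t-BuOOH, DBU, CH2Cl2, rt
Reagents that add atoms: tert-butyl hydroperoxide, CC(C)(C)OO
Why: Weitz–Scheffer epoxidation; peroxide adds axially at C9 anti to the C7 acetate, and the acetate cannot β-eliminate because C6 has no hydrogen.

**Step 6**
Reactants: 7
Product: 8, 5-acetoxy-4-[2-(3,3-dimethyloxiran-2-yl)ethyl]-2,4-dimethylcyclohex-2-en-1-ol (OH trans to OAc)
Conditions: N2H4·H2O, AcOH (cat.), MeOH, 0 °C → rt
Reagents that add atoms: none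
Why: Wharton transposition; the epoxy hydrazone loses N2 to give the C10=C11 alkene and the C9 carbinol with the epoxide C–O configuration retained.

**Step 7**
Reactants: 8
Product: 9, the C9-inverted diacetate (allylic OAc cis to the C7 OAc and the C6 methyl)
Conditions: AcOH, PPh3, DIAD, THF, 0 °C
Reagents that add atoms: acetic acid, CC(=O)O
Why: Mitsunobu inversion puts the C9 oxygen on the face needed for chirality transfer and installs the acetate required for the Claisen in one operation.

**Step 8 (key step)**
Reactants: 9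
Product: 10, 2-{5-acetoxy-6-[2-(3,3-dimethyloxiran-2-yl)ethyl]-2,6-dimethylcyclohex-2-en-1-yl}acetic acid (CH2CO2H cis to C6-Me and C7-OAc)
Conditions: LDA (2.5 equiv), TMSCl/Et3N, THF, −78 → 60 °C; aq. citric acid
Reagents that add atoms: none
Why: Ireland–Claisen [3,3]-sigmatropic rearrangement of the allylic silyl ketene acetal is suprafacial, so C11–C12 forms on the face of the C9–O bond and sets C11; the non-allylic C7 acetate is regenerated on work-up.

**Step 9**
Reactants: 10
Product: 11, 2-[(5aS,6R,9aS)-3-hydroxy-2,2,5a,7-tetramethyl-2,3,4,5,5a,6,9,9a-octahydrobenzo[b]oxepin-6-yl]acetic acid (trans-fused; C3 epimers)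
Conditions: K2CO3, MeOH, 40 °C; then p-TsOH (cat.), CH2Cl2, 0 °C → rt
Reagents that add atoms: none
Why: The freed C7–OH opens the epoxide at its tertiary carbon (acid-catalysed SN1-like 7-endo opening, as in zoapatanol-type oxepane syntheses), giving the trans-fused oxepane with retention at C7.

**Step 10**
Reactants: 11
Product: 12, 2-[(5aS,6R,7R,9aS)-3-hydroxy-2,2,5a,7-tetramethyldecahydrobenzo[b]oxepin-6-yl]acetic acid
Conditions: H2 (1–3 atm), PtO2, EtOAc, rt
Reagents that add atoms: none
Why: Syn-hydrogenation from the face opposite the axial C6 methyl and the C11 side chain sets C10 (methyl axial, cis to C6-Me), as in drim-7-ene hydrogenations; Pt limits alkene migration.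

**Step 11**
Reactants: 12
Product: 13, (5aS,6R,7R,9aS)-6-(2-hydroxyethyl)-2,2,5a,7-tetramethyldecahydrobenzo[b]oxepin-3-ol
Conditions: LiAlH4, THF, 0 → 65 °C
Reagents that add atoms: none
Why: Hydride reduction of the carboxylic acid to the primary alcohol; ether and carbinol are inert.

**Step 12**
Reactants: 13
Product: 14, (5aS,6R,7R,9aS)-6-(2-iodoethyl)-2,2,5a,7-tetramethyldecahydrobenzo[b]oxepin-3-ol
Conditions: I2, PPh3, imidazole, CH2Cl2, 0 °C
Reagents that add atoms: iodine, II
Why: Appel-type iodination is selective for the unhindered primary alcohol over the hindered secondary C3–OH.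

**Step 13**
Reactants: 15, (S)-(+)-Wieland–Miescher ketone
Product: 16, (S)-5,5,8a-trimethyl-3,5,8,8a-tetrahydronaphthalene-1,6(2H,7H)-dione
Conditions: t-BuOK (2.5 equiv), t-BuOH, rt; MeI
Reagents that add atoms: iodomethane, CI
Why: Deconjugative α,α-dimethylation through the extended dienolate installs the C4′ gem-dimethyl group and moves the alkene to Δ5′; C10′ is untouched.

**Step 14**
Reactants: 16
Product: 17, (S)-5,5,8a-trimethyl-8,8a-dihydronaphthalene-1,3,6(2H,5H,7H)-trione (largely enolised)
Conditions: CrO3, 3,5-dimethylpyrazole, CH2Cl2, −20 °C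
Reagents that add atoms: chromium trioxide, O=[Cr](=O)=O
Why: Allylic oxidation of the only allylic CH2 (C7′), as for Δ5-steroids to 7-ketones, creates the C7′/C9′ 1,3-dicarbonyl.

**Step 15**
Reactants: 17
Product: 18, (8aS)-2,5,5,8a-tetramethyl-8,8a-dihydronaphthalene-1,3,6(2H,5H,7H)-trione
Conditions: MeI, K2CO3, acetone, reflux
Reagents that add atoms: iodomethane, CI
Why: C-alkylation of the uniquely acidic 1,3-dicarbonyl carbon C8′, chemoselective over C2′.

**Step 16**
Reactants: 18
Product: 19, (S)-3-methoxy-2,5,5,8a-tetramethyl-8,8a-dihydronaphthalene-1,6(5H,7H)-dione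
Conditions: MeOH, HC(OMe)3, p-TsOH (cat.), rt
Reagents that add atoms: methanol, CO
Why: Acid-catalysed enol etherification gives the thermodynamic vinylogous ester, with OMe on unhindered C7′ conjugated to Δ5′ and the carbonyl left beside quaternary C10′.

**Step 17**
Reactants: 19
Product: 20, 5′,6′-α-epoxide of 19 (epoxide anti to the angular methyl)
Conditions: mCPBA, NaHCO3, CH2Cl2, 0 °C
Reagents that add atoms: mCPBA, OOC(=O)c1cccc(Cl)c1
Why: Electrophilic epoxidation of the γ,δ-alkene of the dienone (as for steroidal 4,6-dien-3-ones), the push–pull C7′=C8′ bond being deactivated; the epoxide configuration is inconsequential.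

**Step 18**
Reactants: 14; 20
Product: 21, coupled epoxy dienone (sodwanone B skeleton with C3–OH in place of the oxepanone C=O and a 5′,6′-epoxide in place of the C5′=C6′(OH) enol)
Conditions: 20: KH (1.05 equiv), THF, 0 °C; 14: t-BuLi (3.0 equiv), Et2O, −78 °C; combine, −78 → −20 °C; then 1 M HCl, THF, 0 °C
Reagents that add atoms: none
Why: With the C3′ ketone masked as its enolate, the primary alkyllithium adds 1,2 to the vinylogous-ester carbonyl C9′, and acid hydrolysis/dehydration (Stork–Danheiser transposition) gives the C7′ enone with the C8′=C9′ bond; no stereocentre is formed.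

**Step 19**
Reactants: 21
Product: 22, 5′,6′-epoxy-5′,6′-dihydro-6′-deoxysodwanone B (3,3′,7′-triketone)
Conditions: Dess–Martin periodinane, NaHCO3, CH2Cl2, rt
Reagents that add atoms: none
Why: Oxidation of the only carbinol converges both C3 epimers on the oxepanone; epoxide and enone are inert.

**Step 20**
Reactants: 22
Product: 23, sodwanone B
Conditions: H2SO4 (cat.), AcOH, rt
Reagents that add atoms: none
Why: Acid-catalysed isomerisation of the α,β-epoxy ketone (opening at tertiary C5′, loss of the C6′ proton) gives the diosphenol, as in the 4,5-epoxy-3-ketone → 4-hydroxy-enone conversion of steroids.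

---

**Compound list**
1 | (S)-(+)-carvone | CC1=CC[C@@H](CC1=O)C(C)=C | starting material
2 | trans-6-methylcarvone | CC1=CC[C@H](C(C)=C)[C@@H](C)C1=O | intermediate
3 | 5-iodo-2-methylpent-2-ene | CC(C)=CCCI | starting material
4 | 6-homoprenyl-6-methylcarvone | CC1=CC[C@H](C(C)=C)[C@@](C)(CCC=C(C)C)C1=O | intermediate
5 | side-chain epoxide (epimers at epoxide CH) | CC1=CC[C@H](C(C)=C)[C@@](C)(CCC2OC2(C)C)C1=O | intermediate
6 | C7 acetate | CC1=CC[C@H](OC(C)=O)[C@@](C)(CCC2OC2(C)C)C1=O | intermediate
7 | epoxy ketone | C[C@]12O[C@H]1C[C@H](OC(C)=O)[C@@](C)(CCC3OC3(C)C)C2=O | intermediate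
8 | Wharton allylic alcohol | CC1=C[C@](C)(CCC2OC2(C)C)[C@@H](OC(C)=O)C[C@@H]1O | intermediate
9 | inverted diacetate | CC1=C[C@](C)(CCC2OC2(C)C)[C@@H](OC(C)=O)C[C@H]1OC(C)=O | intermediate
10 | Ireland–Claisen acid | CC1=CC[C@H](OC(C)=O)[C@@](C)(CCC2OC2(C)C)[C@@H]1CC(=O)O | intermediate
11 | oxepane hydroxy acid (C3 epimers) | OC(=O)C[C@@H]1C(C)=CC[C@@H]2OC(C)(C)C(O)CC[C@]21C | intermediate
12 | saturated hydroxy acid | OC(=O)C[C@@H]1[C@H](C)CC[C@@H]2OC(C)(C)C(O)CC[C@]21C | intermediate
13 | diol | OCC[C@@H]1[C@H](C)CC[C@@H]2OC(C)(C)C(O)CC[C@]21C | intermediate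
14 | left-half iodide | ICC[C@@H]1[C@H](C)CC[C@@H]2OC(C)(C)C(O)CC[C@]21C | intermediate
15 | (S)-(+)-Wieland–Miescher ketone | C[C@]12CCC(=O)C=C1CCCC2=O | starting material
16 | gem-dimethyl Δ5′-dione | C[C@]12CCC(=O)C(C)(C)C1=CCCC2=O | intermediate
17 | ene-trione | C[C@]12CCC(=O)C(C)(C)C1=CC(=O)CC2=O | intermediate
18 | 8′-methyl ene-trione (C8′ epimers/enol) | C[C@]12CCC(=O)C(C)(C)C1=CC(=O)C(C)C2=O | intermediate
19 | vinylogous methyl ester | C[C@]12CCC(=O)C(C)(C)C1=CC(OC)=C(C)C2=O | intermediate
20 | epoxy vinylogous ester | C[C@]12CCC(=O)C(C)(C)[C@@]13O[C@H]3C(OC)=C(C)C2=O | intermediate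
21 | coupled epoxy dienone carbinol (C3 epimers) | CC1=C(CC[C@@H]2[C@H](C)CC[C@@H]3OC(C)(C)C(O)CC[C@]32C)[C@@]2(C)CCC(=O)C(C)(C)[C@@]23O[C@H]3C1=O | intermediate
22 | epoxy triketone | CC1=C(CC[C@@H]2[C@H](C)CC[C@@H]3OC(C)(C)C(=O)CC[C@]32C)[C@@]2(C)CCC(=O)C(C)(C)[C@@]23O[C@H]3C1=O | intermediate
23 | sodwanone B | CC1=C(CC[C@@H]2[C@H](C)CC[C@@H]3OC(C)(C)C(=O)CC[C@]32C)[C@@]2(C)CCC(=O)C(C)(C)C2=C(O)C1=O | target

---

**Totals**
Total steps: 20 (12 left half, 5 right half, 3 union/endgame).
Longest linear sequence: 15 (steps 1–12, then 18–20).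

**Three steps most likely to fail**
- **Step 9** (7-endo vs 6-exo epoxide opening; a tetrahydropyran carbinol may dominate). Fallback: remove the regiochemical choice by Meinwald-isomerising the epoxide to the C3 isopropyl ketone, brominating the tertiary α-carbon (C2) and closing the ether with Ag(I)-promoted attack of C7–OH; the resulting oxepanone is carried as a ketal through the coupling.
- **Step 17** (epoxidation of the hindered Δ5′ bond, on which the step-20 diosphenol unveiling depends). Fallback: install the C6′ oxygen after coupling instead: hydrogenate Δ5′ of 17, carry the saturated series with C3′ as a dioxolane, then form the kinetic C6′ silyl enol ether of the coupled enone, Rubottom-oxidise and oxidise to the 6′,7′-dione, which enolises to the diosphenol.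
- **Step 18** (alkyllithium addition to a hindered vinylogous ester beside an enolate-masked ketone). Fallback: switch to a ketone-tolerant sp3–sp2 cross-coupling: Negishi coupling of the alkylzinc from 14 with the C9′ enol triflate of an 8′-methyl-9′-ketone derived from 16, then oxidation of the bis-allylic C7′ to the dienone.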